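The route rests on cutting the C3–C4 bond of the 6-oxabicyclo[3.2.1]octane-7,8-dione, the bond between the prenyl-bearing CH and the CMe2 group. A metal-hydride hydrogen-atom-transfer (MHAT) radical cyclisation forms it: the tertiary radical made from an isopropenyl group on C5 of a γ-lactone (oxolane-2,4-dione) adds 6-exo to one of two identical (E)-4-oxobut-2-enyl arms on the lactone's α-carbon. The feature exploited is the five-membered lactone ring O6–C7–C1–C8–C5: only the arm cis to the radical can bridge it, so the single stereocentre of the precursor (set by asymmetric enolate hydroxylation) fixes C1 and C3 of the bicycle in one event. Ozonolysis and double Wittig olefination then give both prenyl groups.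

Key step: step 7

Assumption: the sense and level of induction of the chiral oxaziridine on this acyclic 2-alkenyl-1,3-diketone enolate cannot be predicted with certainty. The enantiomer of the reagent that gives the (R)-carbinol is used; both are commercially available.

Remark: any (Z)-arm formed in step 1 converges, because the arm geometry is lost in steps 7 and 8.

Step 1
Reactants: 1 methyl acetoacetate; 2 2-vinyloxirane (2.3 equiv)
Product: 3 methyl (4E)-2-acetyl-6-hydroxy-2-[(2E)-4-hydroxybut-2-en-1-yl]hex-4-enoate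
Conditions: Pd(PPh3)4 (3 mol %), THF, 0 °C to rt
Reagents that add atoms: none
Why: Pd(0) opens the vinyl epoxide to a zwitterionic π-allyl complex whose alkoxide deprotonates the β-keto ester, and C-alkylation at the allyl terminus (Tsuji–Trost allylic alkylation, 1,4-addition) should occur twice to give a quaternary carbon with two identical (E)-arms.

Step 2
Reactants: 3 methyl (4E)-2-acetyl-6-hydroxy-2-[(2E)-4-hydroxybut-2-en-1-yl]hex-4-enoate
Product: 4 methyl (4E)-2-acetyl-6-[(tert-butyldiphenylsilyl)oxy]-2-{(2E)-4-[(tert-butyldiphenylsilyl)oxy]but-2-en-1-yl}hex-4-enoate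
Conditions: TBDPSCl (2.3 equiv), imidazole, DMF, rt
Reagents that add atoms: tert-butyl(chloro)diphenylsilane, CC(C)(C)[Si](Cl)(c1ccccc1)c1ccccc1
Why: Silyl ether protection of the two primary allylic alcohols masks them for the enolate and Lewis-acid steps that follow.

Step 3
Reactants: 4 methyl (4E)-2-acetyl-6-[(tert-butyldiphenylsilyl)oxy]-2-{(2E)-4-[(tert-butyldiphenylsilyl)oxy]but-2-en-1-yl}hex-4-enoate; 5 2-methylpropanoyl chloride
Product: 6 methyl 2,2-bis{(2E)-4-[(tert-butyldiphenylsilyl)oxy]but-2-en-1-yl}-6-methyl-3,5-dioxoheptanoate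
Conditions: MgBr2·OEt2, i-Pr2NEt, CH2Cl2, rt
Reagents that add atoms: none
Why: Soft enolisation of the methyl ketone (its only enolisable site) as a chelated magnesium enolate and C-acylation by the acid chloride (crossed Claisen-type acylation) should give the 1,3-diketone, held as its magnesium chelate against a second acylation.

Step 4
Reactants: 6 methyl 2,2-bis{(2E)-4-[(tert-butyldiphenylsilyl)oxy]but-2-en-1-yl}-6-methyl-3,5-dioxoheptanoate; 7 acetone
Product: 8 methyl 2,2-bis{(2E)-4-[(tert-butyldiphenylsilyl)oxy]but-2-en-1-yl}-6-methyl-3,5-dioxo-4-(propan-2-ylidene)heptanoate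
Conditions: TiCl4, pyridine, acetone (excess), THF, 0 °C to rt
Reagents that add atoms: none
Why: TiCl4/pyridine-mediated Knoevenagel condensation of the 1,3-diketone with acetone installs the three-carbon unit at the central carbon; the alkylidene and its β,γ-unsaturated tautomer give the same enolate in step 5.

Step 5
Reactants: 8 methyl 2,2-bis{(2E)-4-[(tert-butyldiphenylsilyl)oxy]but-2-en-1-yl}-6-methyl-3,5-dioxo-4-(propan-2-ylidene)heptanoate
Product: 10 (5R)-3,3-bis{(2E)-4-[(tert-butyldiphenylsilyl)oxy]but-2-en-1-yl}-5-(2-methylpropanoyl)-5-(prop-1-en-2-yl)oxolane-2,4-dione, via hydroxy ester 9 (not isolated)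
Conditions: KHMDS, THF, −78 °C; [(8,8-dichlorocamphoryl)sulfonyl]oxaziridine (whichever enantiomer delivers (R)-9), −78 to 0 °C; AcOH; then CSA (cat.), toluene, rt to 60 °C
Reagents that add atoms: [(8,8-dichlorocamphoryl)sulfonyl]oxaziridine (the structure does not show its hand), CC1(C)C2CCC13CS(=O)(=O)N4OC34C2(Cl)Cl
Why: KHMDS removes a γ-proton to give the 2-isopropenyl-1,3-diketonate, which the chiral N-sulfonyloxaziridine should hydroxylate at the central carbon (asymmetric enolate hydroxylation, reagent control sets the R carbinol), after which the tertiary alcohol closes the γ-lactone onto the methyl ester (5-exo-trig, helped by the gem-disubstituent effect).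

Step 6
Reactants: 10 (5R)-3,3-bis{(2E)-4-[(tert-butyldiphenylsilyl)oxy]but-2-en-1-yl}-5-(2-methylpropanoyl)-5-(prop-1-en-2-yl)oxolane-2,4-dione
Product: 12 (2E,2'E)-4,4'-[(5R)-5-(2-methylpropanoyl)-2,4-dioxo-5-(prop-1-en-2-yl)oxolane-3,3-diyl]bis(but-2-enal), via diol 11 (not isolated)
Conditions: HF·pyridine, pyridine, THF, 0 °C to rt; crude diol, then MnO2, CH2Cl2, rt
Reagents that add atoms: none
Why: Fluoride-mediated desilylation frees the two allylic alcohols, which MnO2 should oxidise selectively (allylic alcohol oxidation) to the (E)-enals without touching the isopropenyl group or the acid- and oxidant-stable acyloxy diketone.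

Step 7
Reactants: 12 (2E,2'E)-4,4'-[(5R)-5-(2-methylpropanoyl)-2,4-dioxo-5-(prop-1-en-2-yl)oxolane-3,3-diyl]bis(but-2-enal)
Product: 13 (2E)-4-[(1R,3S,5R)-4,4-dimethyl-5-(2-methylpropanoyl)-7,8-dioxo-3-(2-oxoethyl)-6-oxabicyclo[3.2.1]octan-1-yl]but-2-enal
Conditions: Fe(acac)3, PhSiH3, EtOH/(CH2OH)2, 0.02 M, 60 °C
Reagents that add atoms: none
Why: An iron hydride formed from Fe(acac)3 and PhSiH3 transfers H• to the CH2 terminus of the isopropenyl group, the resulting tertiary radical adds to the β-carbon of the enal arm on its own face of the lactone, and the α-formyl radical is reduced by Fe(II) to the enolate and protonated by ethanol. The closest known reaction type is the MHAT-initiated reductive olefin coupling (Giese-type radical conjugate addition) to enals, here in intramolecular form. The ring closed is the cyclohexanone C1–C2–C3–C4–C5–C8 of the bicycle, by 6-exo-trig attack. The bridgehead C1 is fixed by C5, because only the arm cis to the radical-bearing substituent can bridge the five-membered lactone (diastereotopic-group selection), and C3 is set by a chair-like transition state that places the forming CH2CHO arm equatorial (exo), away from the C7(=O)–O6 bridge. The step needs HAT to the isopropenyl group and not to the enals (it is the only electron-rich 1,1-disubstituted alkene), 6-exo over 7-endo attack (polarity match of the nucleophilic radical with the enal β-carbon), and closure faster than 1,2-acyl shift of the β-acyl radical. The gem-disubstitution and the cis arrangement on the ring pre-organise the chain for this.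

Step 8
Reactants: 13 (2E)-4-[(1R,3S,5R)-4,4-dimethyl-5-(2-methylpropanoyl)-7,8-dioxo-3-(2-oxoethyl)-6-oxabicyclo[3.2.1]octan-1-yl]but-2-enal
Product: 14 2,2'-[(1S,3S,5R)-4,4-dimethyl-5-(2-methylpropanoyl)-7,8-dioxo-6-oxabicyclo[3.2.1]octane-1,3-diyl]diacetaldehyde
Conditions: O3, CH2Cl2, −78 °C (indicator end point); PPh3, −78 °C to rt
Reagents that add atoms: ozone, [O-][O+]=O
Why: Ozonolysis of the only remaining C=C bond (the enal) cuts the unused arm back to an acetaldehyde unit, so that both arms end in CH2CHO.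

Step 9
Reactants: 14 2,2'-[(1S,3S,5R)-4,4-dimethyl-5-(2-methylpropanoyl)-7,8-dioxo-6-oxabicyclo[3.2.1]octane-1,3-diyl]diacetaldehyde; 15 isopropyltriphenylphosphonium iodide (2.5 equiv)
Product: 16 (1R,3R,5R)-4,4-dimethyl-1,3-bis(3-methylbut-2-en-1-yl)-5-(2-methylpropanoyl)-6-oxabicyclo[3.2.1]octane-7,8-dione
Conditions: 15, n-BuLi, THF, 0 °C; then 14, −78 to 0 °C
Reagents that add atoms: none
Why: Double Wittig olefination with the non-stabilised isopropylidene ylide should convert both aldehydes into prenyl groups, the two hindered ketones and the lactone being far less reactive at low temperature; C3 is β to the aldehyde and cannot epimerise.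

Compound list
1 | methyl acetoacetate | COC(=O)CC(C)=O | starting material
2 | 2-vinyloxirane (racemic) | C=CC1CO1 | starting material
3 | methyl (4E)-2-acetyl-6-hydroxy-2-[(2E)-4-hydroxybut-2-en-1-yl]hex-4-enoate | COC(=O)C(C/C=C/CO)(C/C=C/CO)C(C)=O | intermediate
4 | methyl (4E)-2-acetyl-6-[(tert-butyldiphenylsilyl)oxy]-2-{(2E)-4-[(tert-butyldiphenylsilyl)oxy]but-2-en-1-yl}hex-4-enoate | COC(=O)C(C/C=C/CO[Si](c1ccccc1)(c1ccccc1)C(C)(C)C)(C/C=C/CO[Si](c1ccccc1)(c1ccccc1)C(C)(C)C)C(C)=O | intermediate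
5 | 2-methylpropanoyl chloride | CC(C)C(Cl)=O | starting material
6 | methyl 2,2-bis{(2E)-4-[(tert-butyldiphenylsilyl)oxy]but-2-en-1-yl}-6-methyl-3,5-dioxoheptanoate | COC(=O)C(C/C=C/CO[Si](c1ccccc1)(c1ccccc1)C(C)(C)C)(C/C=C/CO[Si](c1ccccc1)(c1ccccc1)C(C)(C)C)C(=O)CC(=O)C(C)C | intermediate
7 | acetone | CC(C)=O | starting material
8 | methyl 2,2-bis{(2E)-4-[(tert-butyldiphenylsilyl)oxy]but-2-en-1-yl}-6-methyl-3,5-dioxo-4-(propan-2-ylidene)heptanoate | COC(=O)C(C/C=C/CO[Si](c1ccccc1)(c1ccccc1)C(C)(C)C)(C/C=C/CO[Si](c1ccccc1)(c1ccccc1)C(C)(C)C)C(=O)C(=C(C)C)C(=O)C(C)C | intermediate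
9 | methyl (4R)-2,2-bis{(2E)-4-[(tert-butyldiphenylsilyl)oxy]but-2-en-1-yl}-4-hydroxy-6-methyl-3,5-dioxo-4-(prop-1-en-2-yl)heptanoate | COC(=O)C(C/C=C/CO[Si](c1ccccc1)(c1ccccc1)C(C)(C)C)(C/C=C/CO[Si](c1ccccc1)(c1ccccc1)C(C)(C)C)C(=O)[C@](O)(C(=O)C(C)C)C(C)=C | intermediate (not isolated)
10 | (5R)-3,3-bis{(2E)-4-[(tert-butyldiphenylsilyl)oxy]but-2-en-1-yl}-5-(2-methylpropanoyl)-5-(prop-1-en-2-yl)oxolane-2,4-dione | CC(C)(C)[Si](c1ccccc1)(c1ccccc1)OC/C=C/CC1(C/C=C/CO[Si](c2ccccc2)(c2ccccc2)C(C)(C)C)C(=O)O[C@](C(=O)C(C)C)(C1=O)C(C)=C | intermediate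
11 | (5R)-3,3-bis[(2E)-4-hydroxybut-2-en-1-yl]-5-(2-methylpropanoyl)-5-(prop-1-en-2-yl)oxolane-2,4-dione | OC/C=C/CC1(C/C=C/CO)C(=O)O[C@](C(=O)C(C)C)(C1=O)C(C)=C | intermediate (not isolated)
12 | (2E,2'E)-4,4'-[(5R)-5-(2-methylpropanoyl)-2,4-dioxo-5-(prop-1-en-2-yl)oxolane-3,3-diyl]bis(but-2-enal) | O=C/C=C/CC1(C/C=C/C=O)C(=O)O[C@](C(=O)C(C)C)(C1=O)C(C)=C | intermediate
13 | (2E)-4-[(1R,3S,5R)-4,4-dimethyl-5-(2-methylpropanoyl)-7,8-dioxo-3-(2-oxoethyl)-6-oxabicyclo[3.2.1]octan-1-yl]but-2-enal | O=CC[C@@H]1C[C@@]2(C/C=C/C=O)C(=O)O[C@](C(=O)C(C)C)(C2=O)C1(C)C | intermediate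
14 | 2,2'-[(1S,3S,5R)-4,4-dimethyl-5-(2-methylpropanoyl)-7,8-dioxo-6-oxabicyclo[3.2.1]octane-1,3-diyl]diacetaldehyde | O=CC[C@@H]1C[C@@]2(CC=O)C(=O)O[C@](C(=O)C(C)C)(C2=O)C1(C)C | intermediate
15 | isopropyltriphenylphosphonium iodide | CC(C)[P+](c1ccccc1)(c1ccccc1)c1ccccc1.[I-] | starting material
16 | (1R,3R,5R)-4,4-dimethyl-1,3-bis(3-methylbut-2-en-1-yl)-5-(2-methylpropanoyl)-6-oxabicyclo[3.2.1]octane-7,8-dione | CC(C)=CC[C@@H]1C[C@@]2(CC=C(C)C)C(=O)O[C@](C(=O)C(C)C)(C2=O)C1(C)C | target

Total step count: 9. Longest linear sequence: 9 steps.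

Steps most likely to fail

1. Step 7. The iron hydride/silane/ethanol medium may consume the enals (conjugate reduction, hydrosilylation, acetal formation) before cyclisation, and the β-acyl tertiary radical may undergo a 1,2-acyl shift (Dowd–Beckwith-type) instead of 6-exo closure. The fallback changes the acceptor class and the order of the redox steps, and sets out from 12. Pinnick oxidation (NaClO2, NaH2PO4, 2-methyl-2-butene) gives the bis(enoic acid) F1, and EDC/DMAP/EtSH gives the bis(S-ethyl enethioate) F2. Thioacrylates are inert to the hydride medium and are good radical traps, so the same MHAT cyclisation should give the cyclised thioester F3. Ozonolysis of the remaining enethioate gives the aldehyde thioester F4, and Fukuyama reduction (Et3SiH, Pd/C, acetone) of the saturated thioester comes back to the route at 14.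

2. Step 5. Facial discrimination of the acyclic diketonate by the oxaziridine may be poor, and base-induced acyl migration of the α-hydroxy diketone alkoxide may compete with lactonisation. The fallback replaces asymmetric oxidation by resolution and sets out from 8. KHMDS followed by achiral 3-phenyl-2-(phenylsulfonyl)oxaziridine, cold acidic quench and CSA gives the racemic hydroxy ester F5 (not isolated) and then the racemic lactone F6. Preparative chromatography of F6 on a chiral stationary phase comes back to the route at 10.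

3. Step 4. Condensation at the hindered diketone may stall, and TiCl4 may cleave or ionise the allylic silyl ethers. The fallback uses a hydroalkylation of an alkyne in place of the carbonyl condensation and sets out from 6. In(OTf)3-catalysed addition of the 1,3-diketone to propyne (toluene, sealed tube, 80 °C) gives the 2-isopropenyl-1,3-diketone F7, the β,γ-unsaturated tautomer of 8. F7 gives the same potassium enolate under the conditions of step 5 and so comes back to the route at 10.

Further compounds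
F1 | step 7 | (2E,2'E)-4,4'-[(5R)-5-(2-methylpropanoyl)-2,4-dioxo-5-(prop-1-en-2-yl)oxolane-3,3-diyl]bis(but-2-enoic acid) | OC(=O)/C=C/CC1(C/C=C/C(O)=O)C(=O)O[C@](C(=O)C(C)C)(C1=O)C(C)=C
F2 | step 7 | S,S'-diethyl (2E,2'E)-4,4'-[(5R)-5-(2-methylpropanoyl)-2,4-dioxo-5-(prop-1-en-2-yl)oxolane-3,3-diyl]bis(but-2-enethioate) | CCSC(=O)/C=C/CC1(C/C=C/C(=O)SCC)C(=O)O[C@](C(=O)C(C)C)(C1=O)C(C)=C
F3 | step 7 | S-ethyl (2E)-4-[(1R,3S,5R)-3-[2-(ethylsulfanyl)-2-oxoethyl]-4,4-dimethyl-5-(2-methylpropanoyl)-7,8-dioxo-6-oxabicyclo[3.2.1]octan-1-yl]but-2-enethioate | CCSC(=O)C[C@@H]1C[C@@]2(C/C=C/C(=O)SCC)C(=O)O[C@](C(=O)C(C)C)(C2=O)C1(C)C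
F4 | step 7 | S-ethyl 2-[(1S,3S,5R)-4,4-dimethyl-5-(2-methylpropanoyl)-7,8-dioxo-1-(2-oxoethyl)-6-oxabicyclo[3.2.1]octan-3-yl]ethanethioate | CCSC(=O)C[C@@H]1C[C@@]2(CC=O)C(=O)O[C@](C(=O)C(C)C)(C2=O)C1(C)C
F5 | step 5 | racemic methyl 2,2-bis{(2E)-4-[(tert-butyldiphenylsilyl)oxy]but-2-en-1-yl}-4-hydroxy-6-methyl-3,5-dioxo-4-(prop-1-en-2-yl)heptanoate | COC(=O)C(C/C=C/CO[Si](c1ccccc1)(c1ccccc1)C(C)(C)C)(C/C=C/CO[Si](c1ccccc1)(c1ccccc1)C(C)(C)C)C(=O)C(O)(C(=O)C(C)C)C(C)=C
F6 | step 5 | racemic 3,3-bis{(2E)-4-[(tert-butyldiphenylsilyl)oxy]but-2-en-1-yl}-5-(2-methylpropanoyl)-5-(prop-1-en-2-yl)oxolane-2,4-dione | CC(C)(C)[Si](c1ccccc1)(c1ccccc1)OC/C=C/CC1(C/C=C/CO[Si](c2ccccc2)(c2ccccc2)C(C)(C)C)C(=O)OC(C(=O)C(C)C)(C1=O)C(C)=C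
F7 | step 4 | methyl 2,2-bis{(2E)-4-[(tert-butyldiphenylsilyl)oxy]but-2-en-1-yl}-6-methyl-3,5-dioxo-4-(prop-1-en-2-yl)heptanoate | COC(=O)C(C/C=C/CO[Si](c1ccccc1)(c1ccccc1)C(C)(C)C)(C/C=C/CO[Si](c1ccccc1)(c1ccccc1)C(C)(C)C)C(=O)C(C(C)=C)C(=O)C(C)C
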